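**Retrosynthetic overview**

1. Key disconnection: the C6'–C7' bond in the middle of the side chain (ring atoms O1, O2, C3, C4, C5; side chain C1'–C10' counted outward from C5, C2' bearing CH3, C10' bearing phenyl). It is made last among the C–C bonds, on the intact peroxide, by a one-pot hydroboration/alkyl–alkyl Suzuki–Miyaura coupling of the complete dioxolane ester carrying a C5'=C6' vinyl end with (4-bromobutyl)benzene; this one operation adds ten carbons and the arene.
2. Enabling feature: both oxygen-bearing ring carbons C3 and C5 are quaternary. The O1–O2 bond is therefore shielded and has no α-C–H (no base-induced Kornblum–DeLaMare cleavage), and five sp3 carbons (C1'–C5') keep the reacting C6' away from the 1,2-dioxolane.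
3. 1,2-Dioxolane (the only ring of the target): C5–O by invertive perhydrolysis of an enantiopure oxetane, ring closure by peroxyketalisation of a C3 methyl ketone, C3–CH2CO2Me by alkylation of the peroxycarbenium ion.
4. Stereocentres: C2' from (R)-citronellal; C5 from Sharpless epoxidation, Red-Al opening and oxetane formation; C3 is not controlled by the substrate and is fixed by separating the epimers after the alkylation (step 14).
5. Ring order: oxirane (step 3), then oxetane (step 9), then 1,2-dioxolane (step 13); the two small rings are temporary.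

Key step: step 15

Remark: (R)-citronellal and (4-bromobutyl)benzene are taken as purchased; the carbinol carbon made in step 7 is carried as both epimers because it becomes the C3 ketone in step 12.

**Route**

Step 1
Reactants: 1 (R)-citronellal
Product: 2 (4R)-4,8-dimethylnon-7-en-1-yne
Conditions: dimethyl (1-diazo-2-oxopropyl)phosphonate, K2CO3, MeOH, 0 °C → rt
Reagents that add atoms: dimethyl (1-diazo-2-oxopropyl)phosphonate, COP(=O)(OC)C(=[N+]=[N-])C(C)=O
Why: Seyferth–Gilbert homologation (Ohira–Bestmann variant) turns the aldehyde into the terminal alkyne under carbonate conditions; the only stereocentre (the future C2') is β to the carbonyl and is carried over unchanged from the chiral pool.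

Step 2
Reactants: 2 (4R)-4,8-dimethylnon-7-en-1-yne
Product: 5 (2E,5R)-3,5,9-trimethyldeca-2,8-dien-1-ol, via alkenylalane 3 (not isolated), via lithium alanate 4 (not isolated)
Conditions: Me3Al, Cp2ZrCl2 (cat.), CH2Cl2, 0 °C → rt; evaporate; n-BuLi, hexane/THF, −78 °C; (CH2O)n, → rt; aqueous work-up
Reagents that add atoms: trimethylaluminium, C[Al](C)C; paraformaldehyde (as formaldehyde), C=O
Why: Negishi zirconium-catalysed carboalumination adds CH3 and Al syn across the alkyne with CH3 on the internal carbon, and hydroxymethylation of the derived alanate goes with retention, so the (E)-trisubstituted allylic alcohol should result; the isolated trisubstituted alkene does not react.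

Step 3
Reactants: 5 (2E,5R)-3,5,9-trimethyldeca-2,8-dien-1-ol
Product: 6 [(2S,3S)-3-[(2R)-2,6-dimethylhept-5-en-1-yl]-3-methyloxiran-2-yl]methanol
Conditions: Ti(OiPr)4 (10 mol %), L-(+)-diethyl tartrate (12 mol %), t-BuOOH, 4 Å MS, CH2Cl2, −20 °C
Reagents that add atoms: tert-butyl hydroperoxide, CC(C)(C)OO
Why: Sharpless asymmetric epoxidation; with L-(+)-diethyl tartrate the reagent-controlled oxygen transfer to an (E)-3,3-disubstituted allylic alcohol (geraniol type) gives the (2S,3S)-epoxide, which sets the tertiary C–O carbon (the future C5), and the remote alkene, not being allylic to OH, is left alone.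

Step 4
Reactants: 6 [(2S,3S)-3-[(2R)-2,6-dimethylhept-5-en-1-yl]-3-methyloxiran-2-yl]methanol
Product: 8 (4R)-5-[(2S,3S)-3-(hydroxymethyl)-2-methyloxiran-2-yl]-4-methylpentanal, via ozonide 7 (not isolated)
Conditions: O3, CH2Cl2, −78 °C; then PPh3, −78 °C → rt
Reagents that add atoms: ozone, [O-][O+]=O
Why: Ozonolysis with reductive work-up (phosphine reduction of the ozonide) cleaves the only C=C bond to the aldehyde and acetone without touching the epoxide or any stereocentre.

Step 5
Reactants: 8 (4R)-5-[(2S,3S)-3-(hydroxymethyl)-2-methyloxiran-2-yl]-4-methylpentanal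
Product: 9 [(2S,3S)-3-methyl-3-[(2R)-2-methylhex-5-en-1-yl]oxiran-2-yl]methanol
Conditions: Ph3PCH3Br (2.5 equiv), KHMDS (2.4 equiv), THF, 0 °C; then 8, −78 °C → rt
Reagents that add atoms: methyltriphenylphosphonium bromide, C[P+](c1ccccc1)(c1ccccc1)c1ccccc1.[Br-]
Why: Wittig methylenation with the non-stabilised ylide (the extra equivalent covers the free OH) gives the vinyl terminus that becomes C5'=C6' of the key-step substrate.

Step 6
Reactants: 9 [(2S,3S)-3-methyl-3-[(2R)-2-methylhex-5-en-1-yl]oxiran-2-yl]methanol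
Product: 10 (2R,3S)-3-methyl-3-[(2R)-2-methylhex-5-en-1-yl]oxirane-2-carbaldehyde
Conditions: Dess–Martin periodinane, CH2Cl2, 0 °C → rt
Reagents that add atoms: none
Why: Dess–Martin oxidation stops at the aldehyde under neutral conditions that leave the epoxide and its two stereocentres intact.

Step 7
Reactants: 10 (2R,3S)-3-methyl-3-[(2R)-2-methylhex-5-en-1-yl]oxirane-2-carbaldehyde
Product: 11 (1RS)-1-[(2S,3S)-3-methyl-3-[(2R)-2-methylhex-5-en-1-yl]oxiran-2-yl]ethan-1-ol
Conditions: MeMgBr, THF, −78 °C
Reagents that add atoms: methylmagnesium bromide, C[Mg]Br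
Why: Grignard 1,2-addition to the aldehyde at low temperature; the new carbinol centre forms as both epimers, which is of no consequence because this carbon becomes the C3 ketone in step 12.

Step 8
Reactants: 11 (1RS)-1-[(2S,3S)-3-methyl-3-[(2R)-2-methylhex-5-en-1-yl]oxiran-2-yl]ethan-1-ol
Product: 12 (2RS,4S,6R)-4,6-dimethyldec-9-ene-2,4-diol
Conditions: Red-Al, THF, 0 °C → rt
Reagents that add atoms: none
Why: Red-Al reduction of a 2,3-epoxy alcohol: the aluminium alkoxide delivers hydride intramolecularly to the epoxide carbon next to the carbinol (also the less hindered one), so the 1,3-diol forms and the tertiary C–O bond keeps its configuration.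

Step 9
Reactants: 12 (2RS,4S,6R)-4,6-dimethyldec-9-ene-2,4-diol
Product: 14 (2S,4RS)-2,4-dimethyl-2-[(2R)-2-methylhex-5-en-1-yl]oxetane, via monotosylate 13 (not isolated)
Conditions: n-BuLi (1.0 equiv), THF, 0 °C; TsCl (1.0 equiv), 0 °C → rt; n-BuLi (1.05 equiv), 0 → 50 °C
Reagents that add atoms: none
Why: One-pot monotosylation of the less hindered secondary alkoxide and intramolecular Williamson etherification (4-exo-tet SN2) by the tertiary alkoxide closes the oxetane; the C–O bond at the quaternary carbon is not broken, so its configuration is retained.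

Step 10
Reactants: 14 (2S,4RS)-2,4-dimethyl-2-[(2R)-2-methylhex-5-en-1-yl]oxetane
Product: 15 (2RS,4R,6R)-4-hydroperoxy-4,6-dimethyldec-9-en-2-ol
Conditions: H2O2 (anhydrous, in Et2O, excess), TMSOTf (cat.), Et2O, −78 → 0 °C
Reagents that add atoms: hydrogen peroxide, OO
Why: Lewis acid-promoted perhydrolysis of an oxetane: H2O2 attacks the silyl-activated ring at the tertiary carbon, which carries most of the positive charge, in an SN2-like opening with inversion, and this sets C5 as the (R)-configured tertiary hydroperoxide.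

Step 11
Reactants: 15 (2RS,4R,6R)-4-hydroperoxy-4,6-dimethyldec-9-en-2-ol
Product: 16 (2RS,4R,6R)-4-[(2-methoxypropan-2-yl)peroxy]-4,6-dimethyldec-9-en-2-ol
Conditions: 2-methoxypropene (1.1 equiv), PPTS (cat.), CH2Cl2, −20 °C; Et3N quench
Reagents that add atoms: 2-methoxypropene, COC(C)=C
Why: Acid-catalysed addition of the hydroperoxide, the more nucleophilic OH owing to the α-effect, to the enol ether gives the monoperoxyketal and masks OOH for the oxidation.

Step 12
Reactants: 16 (2RS,4R,6R)-4-[(2-methoxypropan-2-yl)peroxy]-4,6-dimethyldec-9-en-2-ol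
Product: 17 (4R,6R)-4-[(2-methoxypropan-2-yl)peroxy]-4,6-dimethyldec-9-en-2-one
Conditions: Dess–Martin periodinane, pyridine, CH2Cl2, 0 °C → rt
Reagents that add atoms: none
Why: Buffered Dess–Martin oxidation converts the secondary alcohol into the methyl ketone (the future C3) while the peroxyketal and the C5 stereocentre stay untouched.

Step 13
Reactants: 17 (4R,6R)-4-[(2-methoxypropan-2-yl)peroxy]-4,6-dimethyldec-9-en-2-one
Product: 20 (3RS,5R)-3-methoxy-3,5-dimethyl-5-[(2R)-2-methylhex-5-en-1-yl]-1,2-dioxolane, via hydroperoxy ketone 18 (not isolated), via dioxolan-3-ol 19 (not isolated)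
Conditions: p-TsOH·H2O (cat.), MeOH, 0 °C → rt
Reagents that add atoms: methanol, CO
Why: Acid-catalysed transketalisation in methanol frees the hydroperoxide, which adds to the ketone in a 5-exo-trig closure to the peroxyhemiketal, and exchange with methanol gives the 3-methoxy-1,2-dioxolane; C3 forms as both epimers, which is irrelevant because it is ionised in step 14.

Step 14
Reactants: 20 (3RS,5R)-3-methoxy-3,5-dimethyl-5-[(2R)-2-methylhex-5-en-1-yl]-1,2-dioxolane
Product: 22 methyl 2-[(3R,5R)-3,5-dimethyl-5-[(2R)-2-methylhex-5-en-1-yl]-1,2-dioxolan-3-yl]acetate, via peroxycarbenium ion 21 (not isolated)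
Conditions: 1-(tert-butyldimethylsilyloxy)-1-methoxyethene (3 equiv), TiCl4 (1.1 equiv), CH2Cl2, −78 °C; chromatographic (HPLC) separation of the C3 epimers
Reagents that add atoms: 1-(tert-butyldimethylsilyloxy)-1-methoxyethene, C=C(OC)O[Si](C)(C)C(C)(C)C
Why: TiCl4 ionises the peroxyketal to the planar peroxycarbenium ion 21, which is trapped at C3 by the silyl ketene acetal (Mukaiyama-type addition); the two faces differ only by CH3 versus CH2R on the remote C5, so little bias is expected and C3 is fixed by separating the (3R) ester 22 (CH2CO2Me cis to the C5 side chain) from its (3S) epimer.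

Step 15
Reactants: 22 methyl 2-[(3R,5R)-3,5-dimethyl-5-[(2R)-2-methylhex-5-en-1-yl]-1,2-dioxolan-3-yl]acetate; 23 (4-bromobutyl)benzene
Product: 25 methyl 2-[(3R,5R)-3,5-dimethyl-5-[(2R)-2-methyl-10-phenyldecyl]-1,2-dioxolan-3-yl]acetate, via alkylborane 24 (not isolated)
Conditions: 9-BBN, THF, 0 °C → rt; then 23, Pd(OAc)2 (5 mol %), PCy3 (10 mol %), K3PO4·H2O, THF, rt
Reagents that add atoms: none
Why: Anti-Markovnikov syn hydroboration with the bulky dialkylborane puts boron on the terminal carbon C6' only; hydroxide from K3PO4·H2O forms the borate, Pd(0)/PCy3 adds oxidatively (SN2-type) to the primary C–Br bond of 23, the primary alkyl group transmetalates from boron to palladium, and reductive elimination forms the C6'–C7' σ-bond faster than β-hydride elimination. The closest known reaction type is the room-temperature alkyl–alkyl Suzuki–Miyaura coupling of B-alkyl-9-BBN reagents with primary alkyl bromides bearing β-hydrogens, which tolerates esters, and palladium-catalysed couplings are known to proceed in the presence of dialkyl peroxides. No ring is closed and no stereocentre is created; C2', C3 and C5 have no bond that reacts under these conditions and should pass unchanged. The selectivity needed is chemoselectivity for C=C and C–Br over O–O and the ester: the O–O bond lies between the quaternary carbons C3 and C5, so it is shielded and has no α-C–H for base-induced cleavage, the reacting terminus is held away from it by C1'–C5', and phosphate at room temperature is too weak a base to enolise the ester toward retro-Michael opening.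

Step 16
Reactants: 25 methyl 2-[(3R,5R)-3,5-dimethyl-5-[(2R)-2-methyl-10-phenyldecyl]-1,2-dioxolan-3-yl]acetate
Product: 26 2-[(3R,5R)-3,5-dimethyl-5-[(2R)-2-methyl-10-phenyldecyl]-1,2-dioxolan-3-yl]acetic acid
Conditions: LiOH, THF/H2O, 0 °C → rt; then 1 M HCl to pH 3
Reagents that add atoms: lithium hydroxide, [Li+].[OH-]
Why: Saponification of the methyl ester and mild acidification; the dioxolane has no α-hydrogen and should resist hydroxide at 0 °C, and no stereocentre is involved.

**Compound list**

1 | (R)-citronellal, (3R)-3,7-dimethyloct-6-enal | C[C@H](CCC=C(C)C)CC=O | starting material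
2 | (4R)-4,8-dimethylnon-7-en-1-yne | C[C@H](CCC=C(C)C)CC#C | intermediate
3 | dimethyl[(1E,4R)-2,4,8-trimethylnona-1,7-dien-1-yl]alumane (alkenylalane, not isolated) | C[C@H](CCC=C(C)C)C/C(C)=C/[Al](C)C | intermediate
4 | lithium butyl(dimethyl)[(1E,4R)-2,4,8-trimethylnona-1,7-dien-1-yl]aluminate (not isolated) | [Li+].C[C@H](CCC=C(C)C)C/C(C)=C/[Al-](C)(C)CCCC | intermediate
5 | (2E,5R)-3,5,9-trimethyldeca-2,8-dien-1-ol | C[C@H](CCC=C(C)C)C/C(C)=C/CO | intermediate
6 | [(2S,3S)-3-[(2R)-2,6-dimethylhept-5-en-1-yl]-3-methyloxiran-2-yl]methanol | C[C@H](CCC=C(C)C)C[C@]1(C)O[C@H]1CO | intermediate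
7 | [(2S,3S)-3-[(2R)-4-(5,5-dimethyl-1,2,4-trioxolan-3-yl)-2-methylbutyl]-3-methyloxiran-2-yl]methanol (ozonide, not isolated) | C[C@H](CCC1OOC(C)(C)O1)C[C@]2(C)O[C@H]2CO | intermediate
8 | (4R)-5-[(2S,3S)-3-(hydroxymethyl)-2-methyloxiran-2-yl]-4-methylpentanal | C[C@H](CCC=O)C[C@]1(C)O[C@H]1CO | intermediate
9 | [(2S,3S)-3-methyl-3-[(2R)-2-methylhex-5-en-1-yl]oxiran-2-yl]methanol | C[C@H](CCC=C)C[C@]1(C)O[C@H]1CO | intermediate
10 | (2R,3S)-3-methyl-3-[(2R)-2-methylhex-5-en-1-yl]oxirane-2-carbaldehyde | C[C@H](CCC=C)C[C@]1(C)O[C@H]1C=O | intermediate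
11 | (1RS)-1-[(2S,3S)-3-methyl-3-[(2R)-2-methylhex-5-en-1-yl]oxiran-2-yl]ethan-1-ol (both carbinol epimers) | C[C@H](CCC=C)C[C@]1(C)O[C@H]1C(C)O | intermediate
12 | (2RS,4S,6R)-4,6-dimethyldec-9-ene-2,4-diol | C[C@H](CCC=C)C[C@](C)(O)CC(C)O | intermediate
13 | (2RS,4S,6R)-4-hydroxy-4,6-dimethyldec-9-en-2-yl 4-methylbenzenesulfonate (present as its lithium alkoxide, not isolated) | C[C@H](CCC=C)C[C@](C)(O)CC(C)OS(=O)(=O)c1ccc(C)cc1 | intermediate
14 | (2S,4RS)-2,4-dimethyl-2-[(2R)-2-methylhex-5-en-1-yl]oxetane | C[C@H](CCC=C)C[C@@]1(C)CC(C)O1 | intermediate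
15 | (2RS,4R,6R)-4-hydroperoxy-4,6-dimethyldec-9-en-2-ol | C[C@H](CCC=C)C[C@@](C)(OO)CC(C)O | intermediate
16 | (2RS,4R,6R)-4-[(2-methoxypropan-2-yl)peroxy]-4,6-dimethyldec-9-en-2-ol | C[C@H](CCC=C)C[C@@](C)(OOC(C)(C)OC)CC(C)O | intermediate
17 | (4R,6R)-4-[(2-methoxypropan-2-yl)peroxy]-4,6-dimethyldec-9-en-2-one | C[C@H](CCC=C)C[C@@](C)(OOC(C)(C)OC)CC(C)=O | intermediate
18 | (4R,6R)-4-hydroperoxy-4,6-dimethyldec-9-en-2-one (not isolated) | C[C@H](CCC=C)C[C@@](C)(OO)CC(C)=O | intermediate
19 | (3RS,5R)-3,5-dimethyl-5-[(2R)-2-methylhex-5-en-1-yl]-1,2-dioxolan-3-ol (not isolated) | C[C@H](CCC=C)C[C@]1(C)CC(C)(O)OO1 | intermediate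
20 | (3RS,5R)-3-methoxy-3,5-dimethyl-5-[(2R)-2-methylhex-5-en-1-yl]-1,2-dioxolane | C[C@H](CCC=C)C[C@]1(C)CC(C)(OC)OO1 | intermediate
21 | (5R)-3,5-dimethyl-5-[(2R)-2-methylhex-5-en-1-yl]-1,2-dioxolan-3-ylium (peroxycarbenium ion, not isolated) | C[C@H](CCC=C)C[C@]1(C)CC(C)=[O+]O1 | intermediate
22 | methyl 2-[(3R,5R)-3,5-dimethyl-5-[(2R)-2-methylhex-5-en-1-yl]-1,2-dioxolan-3-yl]acetate | C[C@H](CCC=C)C[C@]1(C)C[C@](C)(CC(=O)OC)OO1 | intermediate
23 | (4-bromobutyl)benzene | BrCCCCc1ccccc1 | starting material
24 | methyl 2-[(3R,5R)-5-[(2R)-6-(9-borabicyclo[3.3.1]nonan-9-yl)-2-methylhexyl]-3,5-dimethyl-1,2-dioxolan-3-yl]acetate (not isolated) | C[C@H](CCCCB1C2CCCC1CCC2)C[C@]3(C)C[C@](C)(CC(=O)OC)OO3 | intermediate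
25 | methyl 2-[(3R,5R)-3,5-dimethyl-5-[(2R)-2-methyl-10-phenyldecyl]-1,2-dioxolan-3-yl]acetate | C[C@H](CCCCCCCCc1ccccc1)C[C@]1(C)C[C@](C)(CC(=O)OC)OO1 | intermediate
26 | 2-[(3R,5R)-3,5-dimethyl-5-[(2R)-2-methyl-10-phenyldecyl]-1,2-dioxolan-3-yl]acetic acid | C[C@H](CCCCCCCCc1ccccc1)C[C@]1(C)C[C@](C)(CC(=O)O)OO1 | target

**Step count and risks**

Total step count: 16. Longest linear sequence: 16 steps, from 1 (23 is used as purchased).

Steps most likely to fail:

Step 14. Process at risk: poor facial selectivity in the capture of the peroxycarbenium ion, so that much of the material would end up with the wrong C3 configuration and the epimers could be hard to separate. Fallback: setting out from ketone 17, a Horner–Wadsworth–Emmons olefination (trimethyl phosphonoacetate, NaH, THF, 0 °C) would give methyl (5R,7R)-5-[(2-methoxypropan-2-yl)peroxy]-3,5,7-trimethylundeca-2,10-dienoate F1 as a mixture of alkene isomers. PPTS in methanol would unmask the hydroperoxide, methyl (5R,7R)-5-hydroperoxy-3,5,7-trimethylundeca-2,10-dienoate F2. Diethylamine in 2,2,2-trifluoroethanol would then close the ring by intramolecular conjugate addition of the hydroperoxide (5-exo-trig), coming back to the route at 22. This forms the C3–O bond instead of the C3–C bond. Both alkene isomers should converge on the same pair of C3 epimers. A chair-like transition state with the C5 chain and the CH2CO2Me group pseudo-equatorial points toward 22. Because the addition should be reversible under amine base, the (3S) epimer could be resubmitted.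

Step 15. Process at risk: reductive cleavage of the O–O bond by Pd(0)/phosphine, or β-hydride elimination and protodeboronation outrunning the coupling. Fallback: setting out from 22, hydroboration–oxidation (9-BBN; then NaBO3·4H2O) would give methyl 2-[(3R,5R)-5-[(2R)-6-hydroxy-2-methylhexyl]-3,5-dimethyl-1,2-dioxolan-3-yl]acetate F3. Dess–Martin oxidation would give the aldehyde methyl 2-[(3R,5R)-3,5-dimethyl-5-[(2R)-2-methyl-6-oxohexyl]-1,2-dioxolan-3-yl]acetate F4. A Wittig reaction with the ylide from (4-phenylbutyl)triphenylphosphonium bromide (NaHMDS, THF, −78 °C) would give methyl 2-[(3R,5R)-3,5-dimethyl-5-[(2R,6Z)-2-methyl-10-phenyldec-6-en-1-yl]-1,2-dioxolan-3-yl]acetate F5, in which the same two carbons are joined as a C=C bond. Diimide (potassium azodicarboxylate, AcOH, MeOH, rt) would saturate it without touching O–O, returning to the route at 25.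

Step 10. Process at risk: ionisation of the activated 2,2,4-trisubstituted oxetane (loss of configurational integrity at C5) or attack of H2O2 at the secondary C–O bond. Fallback: the peroxide is introduced on an oxetane without the secondary C–O bond and the C3 methyl carbon is added afterwards. Setting out from epoxy alcohol 9, Red-Al would give (3S,5R)-3,5-dimethylnon-8-ene-1,3-diol F6. TsCl in pyridine would give the primary tosylate (3S,5R)-3-hydroxy-3,5-dimethylnon-8-en-1-yl 4-methylbenzenesulfonate F7, and KOtBu the oxetane (2S)-2-methyl-2-[(2R)-2-methylhex-5-en-1-yl]oxetane F8. Perhydrolysis (H2O2, TMSOTf, Et2O) would give (3R,5R)-3-hydroperoxy-3,5-dimethylnon-8-en-1-ol F9, and 2-methoxypropene/PPTS the peroxyketal (3R,5R)-3-[(2-methoxypropan-2-yl)peroxy]-3,5-dimethylnon-8-en-1-ol F10. Dess–Martin oxidation would give the aldehyde (3R,5R)-3-[(2-methoxypropan-2-yl)peroxy]-3,5-dimethylnon-8-enal F11. MeTi(OiPr)3 (non-basic methyl transfer, THF, −40 °C) would add the methyl group and return to the route at 16.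

Further compounds
F1 | step 14 | methyl (5R,7R)-5-[(2-methoxypropan-2-yl)peroxy]-3,5,7-trimethylundeca-2,10-dienoate (2E/2Z mixture) | C[C@H](CCC=C)C[C@@](C)(OOC(C)(C)OC)CC(C)=CC(=O)OC
F2 | step 14 | methyl (5R,7R)-5-hydroperoxy-3,5,7-trimethylundeca-2,10-dienoate (2E/2Z mixture) | C[C@H](CCC=C)C[C@@](C)(OO)CC(C)=CC(=O)OC
F3 | step 15 | methyl 2-[(3R,5R)-5-[(2R)-6-hydroxy-2-methylhexyl]-3,5-dimethyl-1,2-dioxolan-3-yl]acetate | C[C@H](CCCCO)C[C@]1(C)C[C@](C)(CC(=O)OC)OO1
F4 | step 15 | methyl 2-[(3R,5R)-3,5-dimethyl-5-[(2R)-2-methyl-6-oxohexyl]-1,2-dioxolan-3-yl]acetate | C[C@H](CCCC=O)C[C@]1(C)C[C@](C)(CC(=O)OC)OO1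
F5 | step 15 | methyl 2-[(3R,5R)-3,5-dimethyl-5-[(2R,6Z)-2-methyl-10-phenyldec-6-en-1-yl]-1,2-dioxolan-3-yl]acetate | C[C@H](CCC/C=C\CCCc1ccccc1)C[C@]1(C)C[C@](C)(CC(=O)OC)OO1
F6 | step 10 | (3S,5R)-3,5-dimethylnon-8-ene-1,3-diol | C[C@H](CCC=C)C[C@](C)(O)CCO
F7 | step 10 | (3S,5R)-3-hydroxy-3,5-dimethylnon-8-en-1-yl 4-methylbenzenesulfonate | C[C@H](CCC=C)C[C@](C)(O)CCOS(=O)(=O)c1ccc(C)cc1
F8 | step 10 | (2S)-2-methyl-2-[(2R)-2-methylhex-5-en-1-yl]oxetane | C[C@H](CCC=C)C[C@@]1(C)CCO1
F9 | step 10 | (3R,5R)-3-hydroperoxy-3,5-dimethylnon-8-en-1-ol | C[C@H](CCC=C)C[C@@](C)(OO)CCO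
F10 | step 10 | (3R,5R)-3-[(2-methoxypropan-2-yl)peroxy]-3,5-dimethylnon-8-en-1-ol | C[C@H](CCC=C)C[C@@](C)(OOC(C)(C)OC)CCO
F11 | step 10 | (3R,5R)-3-[(2-methoxypropan-2-yl)peroxy]-3,5-dimethylnon-8-enal | C[C@H](CCC=C)C[C@@](C)(OOC(C)(C)OC)CC=O
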